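The route rests on the C1–C10 bond of the ten-membered carbocycle (germacrane numbering): C1 (secondary, esterified oxygen) and C10 (tertiary carbinol) form a 1,2-diol unit, the retron of a pinacol coupling. A SmI2-mediated ketone–aldehyde pinacol cyclisation closes the cyclodecane ring and creates both carbinol stereocentres in one operation. Its precursor is an open-chain C10 methyl ketone/C1 aldehyde that already holds the 3,4-epoxide and the C5, C6, C7 and C9 stereocentres. It is built from (R)-carvone by cleavage of the ring C=C of cis-carveol (C7, C9), proline-catalysed α-aminoxylation (C6), chelate-controlled (Z)-vinyl addition, directed epoxidation and Zn(BH4)2 reduction (C3–C5).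

Key step: step 18

Remarks before the steps
- Numbering: all compounds carry the locants of the target ring. C1 = CH–OAng next to C10; C2 = CH2; C3/C4 = epoxide (C4 bears methyl C15); C5 = CH–OAc; C6 = CH–OAng; C7 = CH–isopropenyl; C8 = CH2; C9 = CH–OH; C10 = C(OH)CH3 (methyl C14). The target is (1S,3R,4R,5S,6S,7R,9R,10S).
- Carvone mapping: carvone C1 (C=O) becomes C9, C2 (with its methyl) C10/C14, C3 C5, C4 C6, C5 C7 and C6 C8.
- Abbreviations: PMB = 4-methoxybenzyl, DMB = 3,4-dimethoxybenzyl, TES = triethylsilyl, TBS = tert-butyldimethylsilyl, Ang = angeloyl [(Z)-2-methylbut-2-enoyl], DMP = Dess–Martin periodinane.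
- Assumption: 3-[(tert-butyldimethylsilyl)oxy]propanal (13) is taken as a purchasable material.
- Compounds 8–12 and 17–22 carry a temporary carbinol centre at C10, drawn as the expected chelation-controlled 10S epimer. Step 17 erases it, so any minor epimer converges.

Step 1
Reactants: 1 (R)-(−)-carvone
Product: 2 (−)-cis-carveol, (1R,5R)-2-methyl-5-(prop-1-en-2-yl)cyclohex-2-en-1-ol
Conditions: NaBH4, CeCl3·7H2O, MeOH, −20 °C
Reagents that add atoms: none
Why: Luche 1,2-reduction, in which hydride adds to the carbonyl face remote from the isopropenyl group, so that the new hydroxyl (target C9) should end cis to it.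

Step 2
Reactants: 2 (−)-cis-carveol
Product: 3 syn-epoxy alcohol (ring epoxide, hydroxyl and isopropenyl all cis)
Conditions: VO(acac)2 (2 mol %), t-BuOOH, CH2Cl2, 0 °C to rt
Reagents that add atoms: tert-butyl hydroperoxide, CC(C)(C)OO
Why: hydroxyl-directed vanadium-catalysed epoxidation delivers oxygen syn to the allylic hydroxyl on the ring alkene only, so the isolated isopropenyl group should stay untouched.

Step 3
Reactants: 3 syn-epoxy alcohol
Product: 4 PMB ether of 3
Conditions: NaH, PMBCl, n-Bu4NI (cat.), THF–DMF, 0 °C to rt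
Reagents that add atoms: 4-methoxybenzyl chloride, COc1ccc(CCl)cc1
Why: Williamson etherification; the alkoxide is syn to the epoxide and cannot undergo Payne rearrangement, and the PMB ether later serves as the chelating group at C9.

Step 4
Reactants: 4 PMB ether of 3
Product: 6 (3S,5R)-5-[(4-methoxybenzyl)oxy]-6-oxo-3-(prop-1-en-2-yl)heptanal (C5 aldehyde/C10 ketone), via trans-diol 5 (not isolated)
Conditions: H5IO6, THF–H2O, 0 °C to rt
Reagents that add atoms: water, O
Why: acid-mediated epoxide hydrolysis followed by periodate glycol cleavage (Malaprade reaction) cuts the former C2–C3 bond of the carvone ring (target C10/C5) and releases the C10 methyl ketone and the C5 aldehyde with C7 and C9 intact.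

Step 5
Reactants: 6 keto aldehyde
Product: 8 C5,C10-diol with O6–NHPh and O9–PMB, via α-aminoxy keto aldehyde 7 (not isolated)
Conditions: D-proline (20 mol %), PhNO, CHCl3, 4 °C; then Zn(BH4)2, Et2O, −20 °C
Reagents that add atoms: nitrosobenzene, O=Nc1ccccc1
Why: proline enamine catalysis (α-aminoxylation), in which D-proline delivers the nitroso oxygen to the enamine face that gives the (S)-configured C6 under catalyst control, and the in situ reduction stabilises the labile α-aminoxy aldehyde and masks the C10 ketone as a carbinol (chelation-controlled, 9,10-anti).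

Step 6
Reactants: 8 aminoxy diol
Product: 9 5,10-bis-TES ether of 8
Conditions: TESCl, imidazole, CH2Cl2, 0 °C
Reagents that add atoms: chlorotriethylsilane, CC[Si](Cl)(CC)CC
Why: standard silylation of the primary and the secondary hydroxyl while O6 stays masked as the aminoxy group, which differentiates the three oxygens.

Step 7
Reactants: 9 bis-TES ether
Product: 10 C6 alcohol (5,10-bis-TES, 9-PMB)
Conditions: SmI2, THF, rt
Reagents that add atoms: none
Why: single-electron reductive cleavage of the weak N–O bond frees the C6 hydroxyl under neutral conditions that leave silyl and benzyl ethers and the alkene untouched.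

Step 8
Reactants: 10 C6 alcohol
Product: 11 C6 DMB ether
Conditions: 3,4-dimethoxybenzyl trichloroacetimidate, PPTS (10 mol %), CH2Cl2, rt
Reagents that add atoms: 3,4-dimethoxybenzyl 2,2,2-trichloroacetimidate, COc1ccc(COC(=N)C(Cl)(Cl)Cl)cc1OC
Why: acid-catalysed imidate benzylation avoids an alkoxide (no 1,2-silyl migration) and installs a chelating ether that DDQ later removes before the PMB group.

Step 9
Reactants: 11 C6 DMB ether
Product: 12 C5 aldehyde (6-DMB, 9-PMB, 10-TES)
Conditions: (COCl)2, DMSO, CH2Cl2, −78 to −35 °C; then Et3N, −78 to 0 °C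
Reagents that add atoms: none
Why: Swern conditions convert a primary TES ether directly into the aldehyde while the secondary TES ether stays, which saves a separate deprotection.

Step 10
Reactants: 13 3-[(tert-butyldimethylsilyl)oxy]propanal
Product: 14 (Z)-tert-butyl[(4-iodopent-3-en-1-yl)oxy]dimethylsilane
Conditions: [Ph3PCH2CH3]I, n-BuLi, THF, rt; I2, −78 °C; NaN(SiMe3)2, −20 °C; then 13, −78 to −20 °C
Reagents that add atoms: ethyltriphenylphosphonium iodide, CC[P+](c1ccccc1)(c1ccccc1)c1ccccc1.[I-]; iodine, II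
Why: Wittig olefination with the α-iodo ylide (Stork–Zhao type) under kinetic control gives the (Z)-iodoalkene with iodine cis to the chain, which later places C5 cis to C2 as the cis-epoxide requires.

Step 11
Reactants: 12 C5 aldehyde; 14 (Z)-vinyl iodide
Product: 17 (Z)-allylic alcohol with 5,6-syn configuration (C5 epimeric to the target), via vinyllithium 15 (not isolated), via vinylmagnesium bromide 16 (not isolated)
Conditions: 14, t-BuLi, Et2O, −78 °C; MgBr2·OEt2; then 12, MgBr2·OEt2, CH2Cl2, −78 °C
Reagents that add atoms: none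
Why: iodine–lithium exchange and transmetalation keep the alkene geometry, and the vinyl Grignard adds to the MgBr2 chelate of the aldehyde oxygen and the O6 DMB ether from the face opposite C7 (Cram-chelate control), giving the 5,6-syn alcohol, which is deliberately the C5 epimer that step 12 needs.

Step 12
Reactants: 17 (Z)-allylic alcohol
Product: 18 threo 3,4-epoxy-5-ol (C3 and C4 as in the target, C5 still epimeric)
Conditions: mCPBA, NaHCO3, CH2Cl2, −20 to 0 °C
Reagents that add atoms: 3-chloroperoxybenzoic acid, OOC(=O)c1cccc(Cl)c1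
Why: hydroxyl-directed peracid epoxidation (Henbest) under A(1,3) strain control: with C5–H eclipsing the (Z)-alkene, the hydroxyl and the hydrogen-bonded peracid occupy the face opposite C6, which should give the threo epoxy alcohol with the C3/C4 configuration of the target, the trisubstituted allylic alkene reacting faster than the isopropenyl group.

Step 13
Reactants: 18 threo epoxy alcohol
Product: 19 3,4-epoxy-5-ketone
Conditions: DMP, NaHCO3, CH2Cl2, 0 °C to rt
Reagents that add atoms: none
Why: Dess–Martin oxidation under buffered, non-basic conditions removes the temporary C5 centre without epimerising C6 (C4 is quaternary).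

Step 14
Reactants: 19 epoxy ketone
Product: 20 erythro 3,4-epoxy-5-ol (C5 as in the target)
Conditions: Zn(BH4)2, Et2O, −20 °C
Reagents that add atoms: none
Why: chelation-controlled hydride reduction: zinc bridges the carbonyl oxygen with the epoxide oxygen and the O6 ether, and hydride enters anti to the epoxide C3 and to C7, which should give the erythro epoxy alcohol with the 5,6-anti relationship of the target.

Step 15
Reactants: 20 erythro epoxy alcohol
Product: 21 C5 acetate
Conditions: Ac2O, pyridine, DMAP (cat.), CH2Cl2, 0 °C to rt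
Reagents that add atoms: acetic anhydride, CC(=O)OC(C)=O
Why: DMAP-catalysed acetylation of the only free hydroxyl.

Step 16
Reactants: 21 C5 acetate
Product: 22 C1,C10-diol
Conditions: HF·pyridine, pyridine, THF, 0 °C to rt
Reagents that add atoms: none
Why: buffered fluoride desilylation removes the primary TBS and the secondary TES ether while the benzyl ethers, the acetate and the epoxide should survive.

Step 17
Reactants: 22 C1,C10-diol
Product: 23 open-chain C10 methyl ketone/C1 aldehyde
Conditions: DMP, NaHCO3, CH2Cl2, 0 °C to rt (used at once)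
Reagents that add atoms: none
Why: double Dess–Martin oxidation gives the ketone (erasing the temporary C10 centre) and the β,γ-epoxy aldehyde under buffered conditions that avoid base-induced epoxide opening.

Step 18
Reactants: 23 open-chain keto aldehyde
Product: 24 ten-membered 1,10-diol (1S,10R; 6-DMB, 9-PMB, 5-OAc, 3,4-epoxide)
Conditions: SmI2 (4 equiv), THF, −78 °C to rt, slow addition of 23 to a final 2 mM; then aq. NaHCO3
Reagents that add atoms: none
Why: SmI2 reduces the C1 aldehyde (faster than the dialkyl ketone) to a samarium ketyl, which adds to the C10 ketone activated by trivalent samarium, and a second electron transfer gives the diolate, i.e. an intramolecular ketone–aldehyde pinacol coupling whose closest precedents are SmI2 and low-valent titanium pinacol closures of medium and large carbocycles. The cyclodecane ring closes in a 10-exo-trig ketyl addition. C10 is controlled by a five-membered chelate of trivalent samarium between the ketone oxygen and the C9 PMB ether (Cram-chelate), the ketyl attacking the face opposite C8, which should give the 9,10-threo relationship. C1 is expected to follow from an antiperiplanar arrangement of the two samarium-bound oxygens in the ten-membered transition state, which leads to the 1,10-trans (threo) diol typical of pinacol closures of rings of ten or more members. The step needs ketyl formation at the aldehyde only, without loss of the α-alkoxy group of the ketone, the acetate or the 3,4-epoxide; HMPA-free conditions at low temperature should secure this, and slow addition at high dilution suppresses intermolecular coupling.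

Step 19
Reactants: 24 macrocyclic 1,10-diol
Product: 25 1,6,10-triol (9-PMB, 5-OAc)
Conditions: DDQ (1.2 equiv), CH2Cl2–pH 7 buffer, 0 °C
Reagents that add atoms: none
Why: oxidative benzyl ether cleavage by single-electron transfer, in which the more electron-rich DMB ether should be removed before the PMB ether.

Step 20
Reactants: 25 1,6,10-triol
Product: 26 1,6-bis-angelate (9-PMB, 5-OAc, free tertiary C10–OH)
Conditions: angelic acid, 2,4,6-trichlorobenzoyl chloride, Et3N, toluene, rt; then 25, 75 °C
Reagents that add atoms: angelic acid, C/C=C(/C)C(=O)O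
Why: Yamaguchi-type acylation with the preformed mixed anhydride, without DMAP, esterifies the two secondary hydroxyls without Z-to-E isomerisation, while the tertiary C10 hydroxyl should not react.

Step 21
Reactants: 26 1,6-bis-angelate PMB ether
Product: 27 target, (1S,3R,4R,5S,6S,7R,9R,10S)-5-acetoxy-1,6-bis(angeloyloxy)-3,4-epoxygermacr-11-ene-9,10-diol
Conditions: DDQ, CH2Cl2–pH 7 buffer, 0 °C to rt
Reagents that add atoms: none
Why: neutral oxidative PMB cleavage in wet, buffered medium frees the C9 hydroxyl without touching the angelates, the acetate or the epoxide.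

Compound list
1 | (R)-(−)-carvone | CC1=CC[C@H](CC1=O)C(C)=C | starting material
2 | (−)-cis-carveol, (1R,5R) | O[C@H]1C(C)=CC[C@@H](C(C)=C)C1 | intermediate
3 | syn-epoxy alcohol: 1-methyl-4-(prop-1-en-2-yl)-7-oxabicyclo[4.1.0]heptan-2-ol, epoxide, OH and isopropenyl all cis | O[C@H]1[C@@]2(C)O[C@H]2C[C@@H](C(C)=C)C1 | intermediate
4 | PMB ether of 3 | COc1ccc(CO[C@H]2[C@@]3(C)O[C@H]3C[C@@H](C(C)=C)C2)cc1 | intermediate
5 | trans-1,2-diol from hydrolysis of 4 (not isolated) | COc1ccc(CO[C@H]2[C@@](C)(O)[C@H](O)C[C@@H](C(C)=C)C2)cc1 | intermediate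
6 | (3S,5R)-5-[(4-methoxybenzyl)oxy]-6-oxo-3-(prop-1-en-2-yl)heptanal (C5 aldehyde, C10 ketone; C7 and C9 as in 27) | CC(=O)[C@H](OCc1ccc(OC)cc1)C[C@H](C(C)=C)CC=O | intermediate
7 | (2S)-2-(N-phenylaminooxy) derivative of 6 (C6 as in 27; not isolated) | CC(=O)[C@H](OCc1ccc(OC)cc1)C[C@H](C(C)=C)[C@H](ONc1ccccc1)C=O | intermediate
8 | C5,C10-diol with O6–NHPh and O9–PMB (10S; C6, C7, C9 as in 27) | C[C@H](O)[C@H](OCc1ccc(OC)cc1)C[C@H](C(C)=C)[C@H](ONc1ccccc1)CO | intermediate
9 | 5,10-bis-TES ether of 8 | C[C@H](O[Si](CC)(CC)CC)[C@H](OCc1ccc(OC)cc1)C[C@H](C(C)=C)[C@H](ONc1ccccc1)CO[Si](CC)(CC)CC | intermediate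
10 | C6 alcohol (5,10-bis-TES, 9-PMB) | C[C@H](O[Si](CC)(CC)CC)[C@H](OCc1ccc(OC)cc1)C[C@H](C(C)=C)[C@H](O)CO[Si](CC)(CC)CC | intermediate
11 | C6 DMB ether (5,10-bis-TES, 9-PMB) | C[C@H](O[Si](CC)(CC)CC)[C@H](OCc1ccc(OC)cc1)C[C@H](C(C)=C)[C@H](OCc1ccc(OC)c(OC)c1)CO[Si](CC)(CC)CC | intermediate
12 | C5 aldehyde (6-DMB, 9-PMB, 10-TES) | C[C@H](O[Si](CC)(CC)CC)[C@H](OCc1ccc(OC)cc1)C[C@H](C(C)=C)[C@H](OCc1ccc(OC)c(OC)c1)C=O | intermediate
13 | 3-[(tert-butyldimethylsilyl)oxy]propanal | O=CCCO[Si](C)(C)C(C)(C)C | starting material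
14 | (Z)-tert-butyl[(4-iodopent-3-en-1-yl)oxy]dimethylsilane | I/C(C)=C\CCO[Si](C)(C)C(C)(C)C | intermediate
15 | (Z)-vinyllithium from 14 (not isolated) | [Li]/C(C)=C\CCO[Si](C)(C)C(C)(C)C | intermediate
16 | (Z)-vinylmagnesium bromide from 15 (not isolated) | Br[Mg]/C(C)=C\CCO[Si](C)(C)C(C)(C)C | intermediate
17 | (3Z)-allylic alcohol, 5,6-syn (C5 epimeric to 27; 1-TBS, 6-DMB, 9-PMB, 10-TES) | C[C@H](O[Si](CC)(CC)CC)[C@H](OCc1ccc(OC)cc1)C[C@H](C(C)=C)[C@H](OCc1ccc(OC)c(OC)c1)[C@@H](O)/C(C)=C\CCO[Si](C)(C)C(C)(C)C | intermediate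
18 | threo 3,4-epoxy-5-ol (C3, C4 as in 27; C5 epimeric) | C[C@H](O[Si](CC)(CC)CC)[C@H](OCc1ccc(OC)cc1)C[C@H](C(C)=C)[C@H](OCc1ccc(OC)c(OC)c1)[C@@H](O)[C@]1(C)O[C@@H]1CCO[Si](C)(C)C(C)(C)C | intermediate
19 | 3,4-epoxy-5-ketone | C[C@H](O[Si](CC)(CC)CC)[C@H](OCc1ccc(OC)cc1)C[C@H](C(C)=C)[C@H](OCc1ccc(OC)c(OC)c1)C(=O)[C@]1(C)O[C@@H]1CCO[Si](C)(C)C(C)(C)C | intermediate
20 | erythro 3,4-epoxy-5-ol (C3–C7 and C9 as in 27) | C[C@H](O[Si](CC)(CC)CC)[C@H](OCc1ccc(OC)cc1)C[C@H](C(C)=C)[C@H](OCc1ccc(OC)c(OC)c1)[C@H](O)[C@]1(C)O[C@@H]1CCO[Si](C)(C)C(C)(C)C | intermediate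
21 | C5 acetate of 20 | C[C@H](O[Si](CC)(CC)CC)[C@H](OCc1ccc(OC)cc1)C[C@H](C(C)=C)[C@H](OCc1ccc(OC)c(OC)c1)[C@H](OC(C)=O)[C@]1(C)O[C@@H]1CCO[Si](C)(C)C(C)(C)C | intermediate
22 | C1,C10-diol (5-OAc, 6-DMB, 9-PMB, 3,4-epoxide) | C[C@H](O)[C@H](OCc1ccc(OC)cc1)C[C@H](C(C)=C)[C@H](OCc1ccc(OC)c(OC)c1)[C@H](OC(C)=O)[C@]1(C)O[C@@H]1CCO | intermediate
23 | open-chain C10 methyl ketone/C1 aldehyde | CC(=O)[C@H](OCc1ccc(OC)cc1)C[C@H](C(C)=C)[C@H](OCc1ccc(OC)c(OC)c1)[C@H](OC(C)=O)[C@]1(C)O[C@@H]1CC=O | intermediate
24 | ten-membered 1,10-diol (all eight ring stereocentres as in 27; 6-DMB, 9-PMB) | C[C@]2(O)[C@H](OCc1ccc(OC)cc1)C[C@H](C(C)=C)[C@H](OCc1ccc(OC)c(OC)c1)[C@H](OC(C)=O)[C@]1(C)O[C@@H]1C[C@@H]2O | intermediate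
25 | 1,6,10-triol (9-PMB, 5-OAc) | C[C@]2(O)[C@H](OCc1ccc(OC)cc1)C[C@H](C(C)=C)[C@H](O)[C@H](OC(C)=O)[C@]1(C)O[C@@H]1C[C@@H]2O | intermediate
26 | 1,6-bis-angelate 9-PMB ether | C[C@]2(O)[C@H](OCc1ccc(OC)cc1)C[C@H](C(C)=C)[C@H](OC(=O)/C(C)=C\C)[C@H](OC(C)=O)[C@]1(C)O[C@@H]1C[C@@H]2OC(=O)/C(C)=C\C | intermediate
27 | (1S,3R,4R,5S,6S,7R,9R,10S)-5-acetoxy-1,6-bis(angeloyloxy)-3,4-epoxygermacr-11-ene-9,10-diol | C=C(C)[C@H]1C[C@@H](O)[C@](C)(O)[C@@H](OC(=O)/C(C)=C\C)C[C@H]2O[C@@]2(C)[C@@H](OC(C)=O)[C@H]1OC(=O)/C(C)=C\C | target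

Total step count: 21. Longest linear sequence: 20 steps (steps 1–9 and 11–21 from (R)-carvone); step 10 is a one-step side branch.

Steps most likely to fail

1. Step 18 (ring closure). The configuration at C1 is decided by the conformation of the ten-membered transition state and not by a neighbouring stereocentre, so the ketyl may add through the wrong face and give the 1,10-cis diol. The β,γ-epoxy aldehyde may also suffer epoxide opening before cyclisation. Fallback, setting out from 23 and returning at 24: the closure is run as before and the C1-epimeric diol F1 is oxidised at its secondary carbinol with DMP to the macrocyclic α-ketol F2. The tertiary hydroxyl is capped with TMS-imidazole to give the silyl ether F3. Reduction with LiAlH(O-t-Bu)3 in THF at −78 °C under Felkin–Anh control (hydride anti to the C10–OSi bond) should give the 1,10-threo alcohol as its TMS ether F4, and brief citric acid/MeOH treatment returns 24. C1 is then set by carbonyl reduction instead of by the C–C bond formation.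

2. Step 20 (double angeloylation). Acylation of the hindered C6 hydroxyl inside the ring may be slow, so that acetyl migration from O5 to the free O6 and Z-to-E isomerisation of the angelate compete at the temperature needed. Fallback, setting out from 21 and returning at 26: the C6 ester is introduced on the flexible open chain. DDQ removes the DMB ether of 21 to give the C6 alcohol F5, which is acylated with the same mixed anhydride to the C6 angelate F6. HF·pyridine then gives the diol F7, DMP the keto aldehyde F8 and SmI2 the macrocyclic diol F9. Its only free secondary hydroxyl (C1) is angeloylated under the conditions of step 20 to give 26, so the macrocycle undergoes a single acylation at the less hindered position.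

3. Step 11 (chelate-controlled vinyl addition). Chelation may be incomplete and Felkin–Anh addition may compete, which would give the C5 epimer and hence the wrong epoxide face in step 12. Fallback, setting out from 12 and 14 and returning at 17: the coupling is run without regard to C5 (vinyllithium 15, THF, −78 °C), giving 17 together with its 5,6-anti epimer F10. The mixture is oxidised with DMP to the (Z)-enone F11. Felkin–Anh 1,2-reduction with LiBH(s-Bu)3 in THF at −78 °C, with hydride anti to the C6–O bond, should then give the 5,6-syn alcohol 17, so that C5 is set by ketone reduction instead of by the addition.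

Further compounds
F1 | step 18 | C1 epimer of 24 (1,10-cis diol) | C[C@]2(O)[C@H](OCc1ccc(OC)cc1)C[C@H](C(C)=C)[C@H](OCc1ccc(OC)c(OC)c1)[C@H](OC(C)=O)[C@]1(C)O[C@@H]1C[C@H]2O
F2 | step 18 | macrocyclic α-ketol (C1 ketone, C10 tertiary alcohol) | C[C@]2(O)[C@H](OCc1ccc(OC)cc1)C[C@H](C(C)=C)[C@H](OCc1ccc(OC)c(OC)c1)[C@H](OC(C)=O)[C@]1(C)O[C@@H]1CC2=O
F3 | step 18 | C10 O-TMS ether of F2 | C[C@]2(O[Si](C)(C)C)[C@H](OCc1ccc(OC)cc1)C[C@H](C(C)=C)[C@H](OCc1ccc(OC)c(OC)c1)[C@H](OC(C)=O)[C@]1(C)O[C@@H]1CC2=O
F4 | step 18 | C10 O-TMS ether of 24 | C[C@]2(O[Si](C)(C)C)[C@H](OCc1ccc(OC)cc1)C[C@H](C(C)=C)[C@H](OCc1ccc(OC)c(OC)c1)[C@H](OC(C)=O)[C@]1(C)O[C@@H]1C[C@@H]2O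
F5 | step 20 | open-chain C6 alcohol (1-TBS, 5-OAc, 9-PMB, 10-TES) | C[C@H](O[Si](CC)(CC)CC)[C@H](OCc1ccc(OC)cc1)C[C@H](C(C)=C)[C@H](O)[C@H](OC(C)=O)[C@]1(C)O[C@@H]1CCO[Si](C)(C)C(C)(C)C
F6 | step 20 | open-chain C6 angelate (1-TBS, 5-OAc, 9-PMB, 10-TES) | C[C@H](O[Si](CC)(CC)CC)[C@H](OCc1ccc(OC)cc1)C[C@H](C(C)=C)[C@H](OC(=O)/C(C)=C\C)[C@H](OC(C)=O)[C@]1(C)O[C@@H]1CCO[Si](C)(C)C(C)(C)C
F7 | step 20 | C1,C10-diol with C6 angelate | C[C@H](O)[C@H](OCc1ccc(OC)cc1)C[C@H](C(C)=C)[C@H](OC(=O)/C(C)=C\C)[C@H](OC(C)=O)[C@]1(C)O[C@@H]1CCO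
F8 | step 20 | open-chain keto aldehyde with C6 angelate | CC(=O)[C@H](OCc1ccc(OC)cc1)C[C@H](C(C)=C)[C@H](OC(=O)/C(C)=C\C)[C@H](OC(C)=O)[C@]1(C)O[C@@H]1CC=O
F9 | step 20 | macrocyclic 1,10-diol with C6 angelate (9-PMB) | C[C@]2(O)[C@H](OCc1ccc(OC)cc1)C[C@H](C(C)=C)[C@H](OC(=O)/C(C)=C\C)[C@H](OC(C)=O)[C@]1(C)O[C@@H]1C[C@@H]2O
F10 | step 11 | C5 epimer of 17 (5,6-anti allylic alcohol) | C[C@H](O[Si](CC)(CC)CC)[C@H](OCc1ccc(OC)cc1)C[C@H](C(C)=C)[C@H](OCc1ccc(OC)c(OC)c1)[C@H](O)/C(C)=C\CCO[Si](C)(C)C(C)(C)C
F11 | step 11 | (Z)-enone (C5 ketone) | C[C@H](O[Si](CC)(CC)CC)[C@H](OCc1ccc(OC)cc1)C[C@H](C(C)=C)[C@H](OCc1ccc(OC)c(OC)c1)C(=O)/C(C)=C\CCO[Si](C)(C)C(C)(C)C
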